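Amounts first: maple and elm hold the same free monomer and transfer agent as the earlier ochre and grey runs, and all four differ in the loading of initiator.

| setting | ochre | grey | maple | elm |
|---|---|---|---|---|
| free monomer | 0.052 M | 0.052 M | 0.052 M | 0.052 M |
| transfer agent | 0.52 mM | 0.52 mM | 0.520 mM | 0.520 mM |
| initiator | 3.3 mol% | 6 mol% | 5 mol% | 2.5 mol% |
| remark | run made earlier | run made earlier |  |  |
| time |  |  | 3.0 min | 3.0 min |

| run | time / min | monomer in chains / % | free monomer / % |
|---|---|---|---|
| ochre | 0.833 | 36.1 | 64.0 |
| ochre | 1.50 | 50.6 | 48.0 |
| ochre | 2.50 | 63.7 | 35.1 |
| ochre | 3.00 | 68.1 | 30.8 |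
| grey | 0.833 | 56.3 | 42.9 |
| grey | 1.50 | 73.5 | 24.8 |
| grey | 2.50 | 87.0 | 11.6 |
| grey | 3.00 | 91.4 | 8.1 |

(each reading ± 0.5 percentage points)

- which of the two ends with the longer chains by the average number of monomer units in a chain (chains begun, living or dead) ("neither" if they lie within 10%) (maple / elm / neither)
- average number of monomer units in a chain (chains begun, living or dead) at the end, maple
- average number of monomer units in a chain (chains begun, living or dead) at the end, elm

- the average divides the monomer in chains by the number of chains begun, living and dead together
- the numbers in the tables scatter with a standard deviation of 0.5 percentage points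
- the earlier runs do not show the number of chains; that part of a forecast is a guess

Follow one molecule of free monomer: its chance of being taken each minute rises with the initiator charged, so I reckon with the log, ln(charged free monomer / free monomer left). The gap between the grey and ochre logs grows steadily, at 0.440 min⁻¹ up to 1.50 min and 0.445 min⁻¹ up to 3.00 min. Dividing by the extra initiator gives the start of the reckoning:

growth constant = 317 L mol⁻¹ min⁻¹

So maple starts at 0.824 min⁻¹ and elm at 0.412 min⁻¹. Unslowed, that gives logs of 2.47 and 1.24 in 3.0 min.

The ochre log falls below its unslowed value by the shortfall:

shortfall = 0.455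

The steady gap says grey loses about the same with about twice the initiator, so I carry the same shortfall over to maple and elm, which differ from those runs in the loading of initiator. My own reckoning for the two flasks:

maple: log = 2.02, 0.818 of unslowed, free monomer left 13.3%

elm: log = 0.782, 0.631 of unslowed, free monomer left 45.7%

The readings show no chains, so I guess one chain per initiator and no restarts. Length is then the reacted share over the loading: 17.3 for maple and 21.7 for elm, so elm is longer, by a factor of 1.25.

The forecast also names elm, but gives lower lengths, 15.5 for maple and 18.5 for elm: “so I assume about 0.25 mM”.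

    living end + free monomer → dead end B (k = 0.0941 L mol⁻¹ s⁻¹)
    living end + transfer agent → dead chain (kL = 18.9 L mol⁻¹ s⁻¹)
    2 initiator → spent initiator A (k = 4.43 L mol⁻¹ s⁻¹)
    free monomer + initiator → living end + monomer in chains (k = 7.89 L mol⁻¹ s⁻¹)
    free monomer + living end → monomer in chains + living end, rate k5*[living end]*[free monomer] (k = 6.54 L mol⁻¹ s⁻¹)

The flask gives elm, with 17.6 for maple and 22.4 for elm. Elm keeps 44.1% of its free monomer at 3.00 min, which puts its shortfall at 0.419. A neighbouring flask repeats elm with 2.1 × 10⁻⁴ M of transfer agent. That flask ends with 36% of its free monomer left, which puts its shortfall at 0.219, less than elm's, and its length at 25.6.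

All runs are calculated for substances that don't exist, and the scatter is random.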